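**Plan**
1. Cuts: C11'=C12' first, then C11=C12 (two Wittig olefinations on either side of a C10 trienedial). Next come the two acyl–O bonds at O-3 and O-3', then C9–C10 and C9'–C10' (vinyl additions). Two C13 ionone-type ketones remain.
2. Enabling feature: the ε-ring (C1'–C6') differs from a β-ring only in having its alkene at C4'=C5' instead of C5'=C6'. Its H-6' lies on the same ring face as O-3', with the polyene chain on the other face. A β-ring carrying an N=N–H group at C4 on the face of O-3 can therefore pass that hydrogen to C6 as N2 leaves, which shifts the alkene and sets C6' in one event.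
3. Both six-membered rings are taken intact from β-ionone through one common intermediate, (3R,4S)-3,4-epoxy-β-ionone. No carbocycle is built.
4. Forward order of chain assembly: C9'–C10' and C9–C10 (vinyl metal additions), then C11=C12 (β-C15 salt plus C10 dialdehyde gives the C25 aldehyde), and last C11'=C12' (C25 aldehyde plus ε-C15 salt).
5. Stereochemistry: a Mn(salen) epoxidation is the only external source. C3' is the untouched oxirane C3–O bond, and C6' follows by suprafacial 1,3-transfer from C4. C3 of the β-ring needs the opposite spatial sense although it is also called R, and comes from the same carbon by Mitsunobu inversion. The E alkenes come from the Wittig reactions and thermal equilibration.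

Key step: step 4

Assumption: by analogy with indene and 1,2-dihydronaphthalene, the (S,S)-Mn(salen) catalyst is taken to give the (3R,4S)-oxirane. The sense should be verified by correlation at the stage of the 3-hydroxy-α-ionone, and the mirror-image catalyst would be used if it proves opposite.
Numbering: carotenoid numbering is used for every compound (ring C1–C6 with the gem-dimethyl carbon as C1, side chain from C7, primes for the ε-half in the C40 compounds).

Step 1
Reactants: 1 β-ionone
Product: 2 (±)-4-bromo-β-ionone
Conditions: NBS (1.05 equiv), AIBN (cat.), PhCF3, 80 °C; filter, concentrate cold, use at once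
Reagents that add atoms: N-bromosuccinimide, O=C1CCC(=O)N1Br
Why: Wohl–Ziegler allylic bromination, in which the radical chain takes the secondary allylic C4–H next to the tetrasubstituted ring alkene; the new C4 centre is racemic and disappears in step 2.

Step 2
Reactants: 2 (±)-4-bromo-β-ionone
Product: 3 3,4-didehydro-β-ionone
Conditions: N,N-diethylaniline (2 equiv), toluene, 95 °C, N2; cold dilute acid wash
Reagents that add atoms: none
Why: Dehydrobromination by a weakly nucleophilic amine base removes H-3 and Br-4 and is driven by extension of the conjugation to the trienone, the long-used entry to the 3,4-didehydro end group.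

Step 3
Reactants: 3 3,4-didehydro-β-ionone
Product: 4 (3R,4S)-3,4-epoxy-β-ionone
Conditions: (S,S)-N,N'-bis(3,5-di-tert-butylsalicylidene)-1,2-cyclohexanediamino-Mn(III) chloride (5 mol %), NMO (5 equiv), mCPBA (1.5 equiv), CH2Cl2, −78 °C; cold NaHCO3 wash, Et3N-deactivated silica
Reagents that add atoms: 3-chloroperoxybenzoic acid (mCPBA), O=C(OO)c1cccc(Cl)c1
Why: Jacobsen–Katsuki epoxidation, for which conjugated cis-disubstituted ring alkenes are the best substrates while the crowded tetrasubstituted C5=C6 and the electron-poor trans C7=C8 alkenes are poor ones, so the catalyst alone sets C3 (R) and C4 (S); the anhydrous peracid/NMO protocol avoids haloform cleavage of the methyl ketone by hypochlorite.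

Step 4
Reactants: 4 (3R,4S)-3,4-epoxy-β-ionone
Product: 7 (3R,6R)-3-hydroxy-α-ionone, via cis-4-hydrazone adduct 5 (not isolated), via allylic diazene 6 (not isolated)
Conditions: IPNBSH (1.2 equiv), Pd2(dba)3·CHCl3 (2.5 mol %), P(OiPr)3 (20 mol %), THF, 0 → 23 °C; then CF3CH2OH–H2O (1:1), 23 °C
Reagents that add atoms: N-isopropylidene-N'-2-nitrobenzenesulfonyl hydrazine (IPNBSH), CC(C)=NNS(=O)(=O)c1ccccc1[N+](=O)[O-] (its heavy atoms reach 5 and 6 only; 7 keeps none of them)
Why: Proposed new method: oxidative addition of Pd(0) to the allylic C4–O bond of 4 takes place from the face opposite the oxirane oxygen and gives an alkoxide-bearing η3-allyl spanning C4, C5 and C6; this alkoxide takes the acidic N–H proton of IPNBSH, and the resulting nitrogen anion bonds to C4 from the face away from the metal, so two inversions leave N-4 and O-3 on one face in 5. Adding trifluoroethanol–water cleaves the acetone hydrazone, the N-amino sulfonamide expels 2-nitrobenzenesulfinic acid, and diazene 6 rearranges by a concerted six-centre retro-ene shift (H–N=N–C4–C5=C6) in which C6–H forms while C4–N breaks, N2 departs and the alkene ends at C4=C5; only the oxirane is opened and no ring is closed. Nearest precedents are the Pd-catalysed substitution of allylic carbonates with this same hydrazine reagent followed by solvolysis and N2 extrusion, the syn 1,2-opening of diene monoepoxides by acidic N–H compounds under Pd(0), and the catecholborane reduction of enone sulfonylhydrazones, which brings hydrogen onto fully substituted alkene carbons beside quaternary centres; untested is the combination on an oxirane whose vinyl partner is tetrasubstituted and belongs to a dienone. C3 is a spectator and keeps the oxirane C–O configuration (3R), whereas the new C6 centre is dictated by C4, because the shift is suprafacial and therefore sets H-6 on the O-3 face and the butenone chain on the other (6R). Required are bond formation at C4 rather than at C6 or further out at C8, and full cis N/O fidelity: C6 carries no hydrogen and is walled in by the C1 gem-dimethyl group, the neighbouring alkoxide hydrogen-bonds the incoming pronucleophile to the near terminus, and a small phosphite ligand at low Pd loading favours ionisation of the crowded alkene while limiting Pd–Pd face exchange. Loss of N2 offsets the cost of deconjugating the ring alkene, and while the reagent is masked as its acetone hydrazone it cannot condense with the C9 ketone.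

Step 5
Reactants: 7 (3R,6R)-3-hydroxy-α-ionone; 8 vinylmagnesium bromide
Product: 9 (3R,6R)-3-hydroxy-9-vinyl-α-ionol (both C9 epimers)
Conditions: 8 (3 equiv), THF, −78 → −30 °C; pH 7 buffer
Reagents that add atoms: vinylmagnesium bromide 8, C=C[Mg]Br
Why: 1,2-Addition of a vinyl Grignard reagent to the enone carbonyl, the standard ionone to vinylionol conversion; the first equivalent is spent on the C3 hydroxyl, the low temperature leaves the base-sensitive C6–H alone, and the unselective new C9 centre is erased in step 7.

Step 6
Reactants: 9 (3R,6R)-3-hydroxy-9-vinyl-α-ionol; 10 myristoyl chloride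
Product: 11 (3R,6R)-3-myristoyloxy-9-vinyl-α-ionol (both C9 epimers)
Conditions: 10 (1.1 equiv), pyridine, DMAP (cat.), CH2Cl2, 0 °C
Reagents that add atoms: myristoyl chloride 10, CCCCCCCCCCCCCC(=O)Cl
Why: DMAP-catalysed acylation distinguishes the accessible secondary allylic alcohol from the tertiary bis-allylic one, and since the C3–O bond is not broken the 3R configuration is kept.

Step 7
Reactants: 11 (3R,6R)-3-myristoyloxy-9-vinyl-α-ionol
Product: 12 ε-C15 phosphonium bromide, 3-O-myristoyl, (3R,6R,7E,9E)
Conditions: PPh3·HBr (1.0 equiv), CH2Cl2, 0 → 23 °C; trituration with hexane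
Reagents that add atoms: triphenylphosphine hydrobromide, [Br-].c1ccc(cc1)[PH+](c1ccccc1)c1ccccc1
Why: Acid-induced ionisation of the tertiary bis-allylic alcohol and capture of the allyl cation by PPh3 at its primary C11 end (SN1'-type allylic transposition) is the standard preparation of C15 Wittig salts from vinylionols, and one equivalent of phosphine-buffered acid should ionise this carbinol far faster than the secondary allylic ester.

Step 8
Reactants: 4 (3R,4S)-3,4-epoxy-β-ionone; 8 vinylmagnesium bromide
Product: 13 (3R,4S)-3,4-epoxy-9-vinyl-β-ionol (both C9 epimers)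
Conditions: anhydrous CeCl3 (1.5 equiv), 8 (1.5 equiv), THF, −78 °C; pH 7 buffer; used without delay
Reagents that add atoms: vinylmagnesium bromide 8, C=C[Mg]Br
Why: Organocerium 1,2-addition, in which the carbonyl-selective and barely basic vinylcerium reagent adds to the enone at a temperature where oxiranes are inert, so C3 and C4 are untouched and the C9 epimers are of no consequence.

Step 9
Reactants: 13 (3R,4S)-3,4-epoxy-9-vinyl-β-ionol
Product: 14 (3S)-3-hydroxy-9-vinyl-β-ionol (both C9 epimers)
Conditions: LiAlH4 (1.5 equiv), Et2O, 0 → 23 °C; Na2SO4·10H2O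
Reagents that add atoms: none
Why: SN2 opening of a vinyl oxirane by hydride at the activated allylic C4, helped by the syn-axial C1 methyl that hinders the path to C3 and by the fully substituted C6 that shuts off the SN2' path; the C3–O bond is retained and the descriptor changes to 3S only because C4 loses its oxygen.

Step 10
Reactants: 14 (3S)-3-hydroxy-9-vinyl-β-ionol; 15 palmitic acid
Product: 16 (3R)-3-palmitoyloxy-9-vinyl-β-ionol (both C9 epimers)
Conditions: 15 (1.3 equiv), PPh3, DIAD (1.4 equiv each), toluene, 0 → 23 °C
Reagents that add atoms: palmitic acid 15, CCCCCCCCCCCCCCCC(=O)O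
Why: Mitsunobu esterification installs the palmitate and inverts C3 by SN2 displacement of the oxyphosphonium group in one operation, giving 3R, while the tertiary alcohol does not form an oxyphosphonium ion under these near-neutral conditions.

Step 11
Reactants: 16 (3R)-3-palmitoyloxy-9-vinyl-β-ionol
Product: 17 β-C15 phosphonium bromide, 3-O-palmitoyl, (3R,7E,9E)
Conditions: PPh3·HBr (1.0 equiv), CH2Cl2, 0 → 23 °C; trituration with hexane
Reagents that add atoms: triphenylphosphine hydrobromide, [Br-].c1ccc(cc1)[PH+](c1ccccc1)c1ccccc1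
Why: The same SN1'-type conversion of a vinylionol into its C15 Wittig salt, here through a cation further stabilised by the ring alkene, with the homoallylic ester and C3 as spectators.

Step 12
Reactants: 17 β-C15 phosphonium bromide; 18 (2E,4E,6E)-2,7-dimethylocta-2,4,6-trienedial
Product: 20 (3R)-3-palmitoyloxy-12'-apo-β-caroten-12'-al, via β-C15 ylide 19 (not isolated)
Conditions: 18 (2.5 equiv), 1,2-epoxybutane, reflux, N2, dark, slow addition of 17; all-E aldehyde by chromatography and crystallisation, excess 18 recovered
Reagents that add atoms: C10 dialdehyde 18, O=C/C(C)=C/C=C/C=C(C)/C=O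
Why: Wittig olefination with an epoxide as acid scavenger (bromide opens the epoxide and the alkoxide formed deprotonates the salt) builds C11=C12 under almost neutral, ester-safe conditions, and the excess of dialdehyde together with slow addition of the salt holds the reaction at the mono-olefination stage.

Step 13
Reactants: 20 (3R)-3-palmitoyloxy-12'-apo-β-caroten-12'-al; 12 ε-C15 phosphonium bromide
Product: 23 (3R,3'R,6'R)-lutein 3-O-palmitate 3'-O-myristate, via ε-C15 ylide 21 (not isolated), via 11'Z isomer 22 (not isolated)
Conditions: 12 (1.2 equiv), 1,2-epoxybutane, reflux, N2, dark; evaporate; n-heptane, 95 °C, N2; crystallisation from acetone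
Reagents that add atoms: none
Why: Wittig olefination of the C25 aldehyde by the semi-stabilised allylic ylide under the same neutral conditions forms C11'=C12' without harm to either ester or to the C6'–H, the strained 11'Z isomer should relax to the all-E polyene on heating, and no stereocentre is touched.

**Compound list**
1 | β-ionone | CC(=O)/C=C/C1=C(C)CCCC1(C)C | starting material
2 | (±)-4-bromo-β-ionone | CC(=O)/C=C/C1=C(C)C(Br)CCC1(C)C | intermediate
3 | 3,4-didehydro-β-ionone | CC(=O)/C=C/C1=C(C)C=CCC1(C)C | intermediate
4 | (3R,4S)-3,4-epoxy-β-ionone | CC(=O)/C=C/C1=C(C)[C@@H]2O[C@@H]2CC1(C)C | intermediate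
5 | (3R,4S)-3-hydroxy-4-[2-isopropylidene-1-(2-nitrophenylsulfonyl)hydrazinyl]-β-ionone, N-4 cis to O-3 | CC(=O)/C=C/C1=C(C)[C@H](N(N=C(C)C)S(=O)(=O)c2ccccc2[N+](=O)[O-])[C@H](O)CC1(C)C | intermediate
6 | (3R,4S)-4-diazenyl-3-hydroxy-β-ionone, HN=N at C4 cis to O-3 | CC(=O)/C=C/C1=C(C)[C@H](N=N)[C@H](O)CC1(C)C | intermediate
7 | (3R,6R)-3-hydroxy-α-ionone, OH and side chain trans | CC(=O)/C=C/[C@H]1C(C)=C[C@H](O)CC1(C)C | intermediate
8 | vinylmagnesium bromide | C=C[Mg]Br | starting material
9 | (3R,6R)-3-hydroxy-9-vinyl-α-ionol, (1E)-1-[(1R,4R)-4-hydroxy-2,6,6-trimethylcyclohex-2-en-1-yl]-3-methylpenta-1,4-dien-3-ol, both C9 epimers | C=CC(C)(O)/C=C/[C@H]1C(C)=C[C@H](O)CC1(C)C | intermediate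
10 | myristoyl chloride | CCCCCCCCCCCCCC(=O)Cl | starting material
11 | (3R,6R)-3-myristoyloxy-9-vinyl-α-ionol, both C9 epimers | C=CC(C)(O)/C=C/[C@H]1C(C)=C[C@H](OC(=O)CCCCCCCCCCCCC)CC1(C)C | intermediate
12 | [(2E,4E)-3-methyl-5-[(1R,4R)-2,6,6-trimethyl-4-(tetradecanoyloxy)cyclohex-2-en-1-yl]penta-2,4-dienyl]triphenylphosphonium bromide | [Br-].c1ccccc1[P+](c1ccccc1)(c1ccccc1)C/C=C(C)/C=C/[C@H]1C(C)=C[C@H](OC(=O)CCCCCCCCCCCCC)CC1(C)C | intermediate
13 | (3R,4S)-3,4-epoxy-9-vinyl-β-ionol, both C9 epimers | C=CC(C)(O)/C=C/C1=C(C)[C@@H]2O[C@@H]2CC1(C)C | intermediate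
14 | (3S)-3-hydroxy-9-vinyl-β-ionol, both C9 epimers | O[C@H]1CC(C)=C(/C=C/C(C)(O)C=C)C(C)(C)C1 | intermediate
15 | palmitic acid | CCCCCCCCCCCCCCCC(=O)O | starting material
16 | (3R)-3-palmitoyloxy-9-vinyl-β-ionol, both C9 epimers | CCCCCCCCCCCCCCCC(=O)O[C@@H]1CC(C)=C(/C=C/C(C)(O)C=C)C(C)(C)C1 | intermediate
17 | [(2E,4E)-5-[(4R)-4-(hexadecanoyloxy)-2,6,6-trimethylcyclohex-1-en-1-yl]-3-methylpenta-2,4-dienyl]triphenylphosphonium bromide | CCCCCCCCCCCCCCCC(=O)O[C@@H]1CC(C)=C(/C=C/C(C)=C/C[P+](c2ccccc2)(c2ccccc2)c2ccccc2)C(C)(C)C1.[Br-] | intermediate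
18 | (2E,4E,6E)-2,7-dimethylocta-2,4,6-trienedial | O=C/C(C)=C/C=C/C=C(C)/C=O | starting material
19 | ylide of 17 (C11=PPh3) | CCCCCCCCCCCCCCCC(=O)O[C@@H]1CC(C)=C(/C=C/C(C)=C/C=P(c2ccccc2)(c2ccccc2)c2ccccc2)C(C)(C)C1 | intermediate
20 | (3R)-3-palmitoyloxy-12'-apo-β-caroten-12'-al, all-E | CCCCCCCCCCCCCCCC(=O)O[C@@H]1CC(C)=C(/C=C/C(C)=C/C=C/C(C)=C/C=C/C=C(C)/C=O)C(C)(C)C1 | intermediate
21 | ylide of 12 (C11'=PPh3) | c1ccccc1P(c1ccccc1)(c1ccccc1)=C/C=C(C)/C=C/[C@H]1C(C)=C[C@H](OC(=O)CCCCCCCCCCCCC)CC1(C)C | intermediate
22 | (11'Z)-isomer of 23 | CCCCCCCCCCCCCCCC(=O)O[C@@H]1CC(C)=C(/C=C/C(C)=C/C=C/C(C)=C/C=C/C=C(C)/C=C\C=C(C)\C=C\[C@H]2C(C)=C[C@H](OC(=O)CCCCCCCCCCCCC)CC2(C)C)C(C)(C)C1 | intermediate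
23 | (all-E,3R,3'R,6'R)-lutein 3-O-palmitate 3'-O-myristate | CCCCCCCCCCCCCCCC(=O)O[C@@H]1CC(C)=C(/C=C/C(C)=C/C=C/C(C)=C/C=C/C=C(C)/C=C/C=C(C)/C=C/[C@H]2C(C)=C[C@H](OC(=O)CCCCCCCCCCCCC)CC2(C)C)C(C)(C)C1 | target

**Step count**
- Total step count: 13.
- Longest linear sequence: 9 steps (1, 2, 3, 8, 9, 10, 11, 12, 13). The ε-branch runs over 8 steps (1–7, 13).

**Steps most likely to fail**

Step 4 (proposed new method). Several things may go wrong:
- Palladium may fail to ionise the oxirane across the crowded, electron-poor tetrasubstituted alkene.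
- Palladium may instead isomerise the oxirane by hydride shift.
- The nitrogen anion may add at the remote end of the extended π-system.
- Face exchange of the allyl complex may erode the cis N/O relationship.
- The freed hydrazine may condense with the ketone before it fragments.

The fallback uses known chemistry, sets out from 4 and returns at 7. It makes the C4–N bond by Mitsunobu displacement instead of by palladium. Dilute perchloric acid in aqueous THF at 0 °C should open 4 anti at the allylic C4 to (3R,4R)-3,4-dihydroxy-β-ionone F1. TBSCl and imidazole should silylate the less hindered C3 hydroxyl to (3R,4R)-3-(tert-butyldimethylsilyloxy)-4-hydroxy-β-ionone F2; this also prevents re-closure to the oxirane. PPh3, DEAD and IPNBSH then displace the allylic C4 hydroxyl with inversion to the 3-O-TBS cis-4-hydrazone adduct F3. In the same flask, trifluoroethanol–water takes F3 through the 3-O-TBS allylic diazene F4 to (3R,6R)-3-(tert-butyldimethylsilyloxy)-α-ionone F5. HF·pyridine in THF frees 7.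

Step 3. Oxygen transfer may be insufficiently face-selective, which would carry diastereomers into the final coupling. It may also compete at C5=C6, and the dienyl oxirane may open or rearrange during isolation. The fallback sets out from 3 and returns at 4, and replaces asymmetric catalysis by a resolution. NBS in aqueous DME should add bromine and hydroxyl anti across C3=C4, with water entering at the allylic C4, to give racemic trans-3-bromo-4-hydroxy-β-ionone F6. A lipase chosen by screening, with vinyl acetate, acetylates one antipode to (3R,4R)-4-acetoxy-3-bromo-β-ionone F7 and leaves (3S,4S)-3-bromo-4-hydroxy-β-ionone F8. After separation, K2CO3 in methanol closes F8 by internal SN2 displacement at C3 to 4.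

Step 10. The activated C3 oxygen may be lost by E2 elimination towards the conjugated triene. Substitution may be slow because the weakly acidic fatty carboxylate must approach syn-axial to a C1 methyl. The tertiary bis-allylic alcohol may ionise. The fallback sets out from 3 and returns at 16, and removes the inversion altogether. The mirror-image (R,R)-Mn(salen) catalyst under the conditions of step 3 should give (3S,4R)-3,4-epoxy-β-ionone F9. Vinylcerium addition as in step 8 gives (3S,4R)-3,4-epoxy-9-vinyl-β-ionol F10, and LiAlH4 as in step 9 gives (3R)-3-hydroxy-9-vinyl-β-ionol F11. A carbodiimide esterification with 15 (EDC, DMAP, CH2Cl2) then acylates the secondary alcohol with retention to 16.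

**Further compounds**
F1 | step 4 | (3R,4R)-3,4-dihydroxy-β-ionone | CC(=O)/C=C/C1=C(C)[C@@H](O)[C@H](O)CC1(C)C
F2 | step 4 | (3R,4R)-3-(tert-butyldimethylsilyloxy)-4-hydroxy-β-ionone | CC(=O)/C=C/C1=C(C)[C@@H](O)[C@H](O[Si](C)(C)C(C)(C)C)CC1(C)C
F3 | step 4 | 3-O-TBS cis-4-hydrazone adduct, (3R,4S) | CC(=O)/C=C/C1=C(C)[C@H](N(N=C(C)C)S(=O)(=O)c2ccccc2[N+](=O)[O-])[C@H](O[Si](C)(C)C(C)(C)C)CC1(C)C
F4 | step 4 | 3-O-TBS allylic diazene, (3R,4S) | CC(=O)/C=C/C1=C(C)[C@H](N=N)[C@H](O[Si](C)(C)C(C)(C)C)CC1(C)C
F5 | step 4 | (3R,6R)-3-(tert-butyldimethylsilyloxy)-α-ionone | CC(=O)/C=C/[C@H]1C(C)=C[C@H](O[Si](C)(C)C(C)(C)C)CC1(C)C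
F6 | step 3 | racemic trans-3-bromo-4-hydroxy-β-ionone (racemate, the 3S,4S enantiomer is drawn) | CC(=O)/C=C/C1=C(C)[C@H](O)[C@@H](Br)CC1(C)C
F7 | step 3 | (3R,4R)-4-acetoxy-3-bromo-β-ionone | CC(=O)/C=C/C1=C(C)[C@@H](OC(C)=O)[C@H](Br)CC1(C)C
F8 | step 3 | (3S,4S)-3-bromo-4-hydroxy-β-ionone | CC(=O)/C=C/C1=C(C)[C@H](O)[C@@H](Br)CC1(C)C
F9 | step 10 | (3S,4R)-3,4-epoxy-β-ionone | CC(=O)/C=C/C1=C(C)[C@H]2O[C@H]2CC1(C)C
F10 | step 10 | (3S,4R)-3,4-epoxy-9-vinyl-β-ionol, both C9 epimers | C=CC(C)(O)/C=C/C1=C(C)[C@H]2O[C@H]2CC1(C)C
F11 | step 10 | (3R)-3-hydroxy-9-vinyl-β-ionol, both C9 epimers | O[C@@H]1CC(C)=C(/C=C/C(C)(O)C=C)C(C)(C)C1
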